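**Retrosynthetic overview**
1. Target 20 ⇐ trimethyl ester 19 ⇐ Δ5(6)-ene 17: C5–H by face-selective conjugate reduction (sets the trans A/B fusion), then C6 equilibration.
2. Ring A (last ring): C4–C5 bond by ester-enolate addition–elimination on the C5 enol triflate 15; C18 by dienolate methylation.
3. Ring B: Dieckmann closure C10→C5 of triester 11, then alkylation of C10 with the C1–C4/C19 chain.
4. Ring D: ketyl–alkyne closure C13–C16 of propargyl ketone 10; quaternary C8 from two successive conjugate additions (malonate, then propargyl) to the ring C enone.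
5. Ring C and the first stereocentre (C9): amine-catalysed Michael addition of methyl 4-oxobutanoate to methyl vinyl ketone, then aldol condensation. Ring order: C → D → B → A.

Assumption: carbon numbers and α/β are those of the gibberellane skeleton of the target (α = face of the C19/C20 carboxyls). The (S)-catalyst in step 1 is taken to give (S)-3, as the usual shielding model for diarylprolinol ether enamines predicts; if the sense were opposite, the (R)-catalyst is used.

**Step 1**
Reactants: 1 methyl 4-oxobutanoate; 2 but-3-en-2-one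
Product: 3 methyl (3S)-3-formyl-6-oxoheptanoate
Conditions: (S)-2-[methoxy(diphenyl)methyl]pyrrolidine (5 mol%), ethyl 3,4-dihydroxybenzoate (20 mol%), neat, 4 °C
Reagents that add atoms: none
Why: Enamine-mediated Michael addition of an aldehyde to a vinyl ketone: one face of the anti-E enamine of 1 is shielded by the methoxy(diphenyl)methyl group, so 2 adds to the open face and sets C9, the only stereocentre made under catalyst control.

**Step 2**
Reactants: 3 methyl (3S)-3-formyl-6-oxoheptanoate
Product: 4 methyl 2-[(1S)-4-oxocyclohex-2-en-1-yl]acetate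
Conditions: TsOH·H2O (10 mol%), PhMe, 80 °C (–H2O)
Reagents that add atoms: none
Why: Acid-catalysed intramolecular aldol condensation (Robinson-type closure of ring C): the methyl ketone enol attacks the aldehyde and dehydration gives the enone, with C9 kept as the γ-carbon.

**Step 3**
Reactants: 4 methyl 2-[(1S)-4-oxocyclohex-2-en-1-yl]acetate; 5 dimethyl malonate
Product: 7 dimethyl 2-[(1S,6S)-6-(2-methoxy-2-oxoethyl)-3-(trimethylsilyloxy)cyclohex-2-en-1-yl]propanedioate, via silyl ketene acetal 6 (not isolated)
Conditions: 5, Et3N, Me3SiOTf (slight excess), CH2Cl2, 0 °C; then 4, –78 → –30 °C; non-aqueous work-up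
Reagents that add atoms: trimethylsilyl trifluoromethanesulfonate, C[Si](C)(C)OS(=O)(=O)C(F)(F)F
Why: Mukaiyama–Michael addition with silyl transfer: the malonate ketene acetal adds to the unsubstituted β-carbon C8 and the ketone is captured regiospecifically as the C13–C14 silyl enol ether needed for step 4 (the new C8–H centre, trans to the C9 arm, is erased there).

**Step 4**
Reactants: 7 dimethyl 2-[(1S,6S)-6-(2-methoxy-2-oxoethyl)-3-(trimethylsilyloxy)cyclohex-2-en-1-yl]propanedioate
Product: 8 dimethyl 2-[(6S)-6-(2-methoxy-2-oxoethyl)-3-oxocyclohex-1-en-1-yl]propanedioate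
Conditions: Pd(OAc)2 (1.05 equiv), MeCN, 25 °C
Reagents that add atoms: none
Why: Saegusa–Ito oxidation: palladation of the silyl enol ether at C14 and β-hydride loss from C8 regenerate the enone on the substituted side only, giving the β,β-disubstituted acceptor with C9 untouched.

**Step 5**
Reactants: 8 dimethyl 2-[(6S)-6-(2-methoxy-2-oxoethyl)-3-oxocyclohex-1-en-1-yl]propanedioate; 9 tributyl(propa-1,2-dien-1-yl)stannane
Product: 10 dimethyl 2-[(1S,2S)-2-(2-methoxy-2-oxoethyl)-5-oxo-1-(prop-2-yn-1-yl)cyclohexyl]propanedioate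
Conditions: TiCl4 (2.2 equiv), CH2Cl2, –78 °C; then 9, –78 → –40 °C; aq. NaHCO3
Reagents that add atoms: none
Why: Lewis-acid-promoted conjugate propargylation (Sakurai-type SE2′ addition of an allenylstannane): the stannane attacks the activated C8 opposite the pseudo-axial C9 acetate arm, creating quaternary C8 with the propargyl group trans and the malonate cis to that arm, as rings B and D require.

**Step 6**
Reactants: 10 dimethyl 2-[(1S,2S)-2-(2-methoxy-2-oxoethyl)-5-oxo-1-(prop-2-yn-1-yl)cyclohexyl]propanedioate
Product: 11 dimethyl 2-[(1S,2S,5S)-5-hydroxy-2-(2-methoxy-2-oxoethyl)-6-methylidenebicyclo[3.2.1]octan-1-yl]propanedioate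
Conditions: SmI2 (2.5 equiv), HMPA, t-BuOH, THF, 0 °C
Reagents that add atoms: none
Why: Ketyl–alkyne reductive cyclisation (5-exo-dig): the ketyl radical generated at C13 by SmI2 adds to the internal alkyne carbon C16 of the axial propargyl group, forming ring D with the bridgehead 13-OH and the 16-methylene in one step; the bridgehead configuration is dictated by C8.

**Step 7**
Reactants: 11 dimethyl 2-[(1S,2S,5S)-5-hydroxy-2-(2-methoxy-2-oxoethyl)-6-methylidenebicyclo[3.2.1]octan-1-yl]propanedioate; 12 methyl 5-bromopentanoate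
Product: 14 trimethyl 13-hydroxy-5-oxo-4,5-seco-18-nor-ent-gibberell-16-ene-7,19,20-trioate, via Dieckmann keto diester 13 (not isolated)
Conditions: NaOMe (1.2 equiv), MeOH, 65 °C; evaporate; then 12, Bu4NI (cat.), DMF, 50 °C
Reagents that add atoms: none
Why: Dieckmann condensation then C-alkylation of the β-keto ester enolate: under the reversible conditions only attack of the C10 acetate carbon on a malonate ester gives an enolisable, hence trapped, β-keto ester (ring B, cis-fused because the two arms are cis). The bromide then alkylates the less hindered C10 (C6 is flanked by quaternary C8) from the β face, anti to C11, which sets C10 with C1 β and C20 α.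

**Step 8**
Reactants: 14 trimethyl 13-hydroxy-5-oxo-4,5-seco-18-nor-ent-gibberell-16-ene-7,19,20-trioate
Product: 15 trimethyl 13-hydroxy-5-(trifluoromethanesulfonyloxy)-4,5-seco-18-nor-ent-gibberella-5,16-diene-7,19,20-trioate
Conditions: NaH (1.1 equiv), PhNTf2, THF, 0 → 25 °C
Reagents that add atoms: N-phenylbis(trifluoromethanesulfonimide), O=S(=O)(N(c1ccccc1)S(=O)(=O)C(F)(F)F)C(F)(F)F
Why: O-Sulfonylation of a β-keto ester enolate: the ketone can enolise only towards C6, so a single enol triflate forms, a vinylogous acyl triflate electrophilic at C5; one equivalent of NaH deprotonates the β-keto ester and not the tertiary alcohol.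

**Step 9**
Reactants: 15 trimethyl 13-hydroxy-5-(trifluoromethanesulfonyloxy)-4,5-seco-18-nor-ent-gibberella-5,16-diene-7,19,20-trioate
Product: 17 trimethyl 13-hydroxy-ent-gibberella-5,16-diene-7,19,20-trioate, via nor-methyl diene triester 16 (not isolated)
Conditions: LiN(iPr)2 (3.3 equiv), THF, –78 → –20 °C; then MeI, –78 → 0 °C
Reagents that add atoms: iodomethane, CI
Why: Proposed new method: a transition-metal-free ring closure in which the lithium enolate of the C19 ester adds 6-exo to C5 (the β-carbon of the β-triflyloxy acrylate) and the resulting C6 ester enolate expels triflate (addition–elimination at a vinylic carbon), after which excess amide base converts the doubly activated C4–H of 16 into a cross-conjugated dienolate that MeI methylates at C4 from the β face, anti to the pseudo-axial C20 ester, the C6 terminus next to quaternary C8 being too hindered to react; the closest known chemistry is the Weiler-type coupling of R2CuLi reagents with enol phosphates or triflates of β-keto esters and the α-alkylation of glutaconate-type dienolates, but an intramolecular ester-enolate version that closes a ring and sets a quaternary centre in one flask has not been shown.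

**Step 10**
Reactants: 17 trimethyl 13-hydroxy-ent-gibberella-5,16-diene-7,19,20-trioate
Product: 19 trimethyl 13-hydroxy-ent-gibberell-16-ene-7,19,20-trioate (trimethyl ester of the target), via 6-epi triester 18 (not isolated)
Conditions: Mg, MeOH, 0 → 25 °C; then NaOMe, MeOH, 60 °C
Reagents that add atoms: none
Why: Single-electron conjugate reduction of an enoate: in the chair of ring A the C19 and C20 esters are both axial on the α face and block it, so C5 is protonated axially from the β face (5-H β, trans A/B fusion); the kinetically protonated C6 ester is then epimerised by methoxide to the more stable natural 6β-CO2Me, trans to C4.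

**Step 11**
Reactants: 19 trimethyl 13-hydroxy-ent-gibberell-16-ene-7,19,20-trioate
Product: 20 13-hydroxy-ent-gibberell-16-ene-7,19,20-trioic acid (the target gibberellin)
Conditions: LiSCH2CH2CH3 (10 equiv), HMPA, 25 → 50 °C; then 1 M HCl, 0 °C
Reagents that add atoms: none
Why: SN2 dealkylation of methyl esters by a thiolate: attack at the methyl carbons bypasses the hindered acyl carbons of the neopentyl C19 and C20 esters and leaves the tertiary allylic alcohol and the exocyclic alkene untouched.

**Compound list**
1 | methyl 4-oxobutanoate | COC(=O)CCC=O | starting material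
2 | but-3-en-2-one (methyl vinyl ketone) | CC(=O)C=C | starting material
3 | methyl (3S)-3-formyl-6-oxoheptanoate | O=C[C@H](CC(=O)OC)CCC(C)=O | intermediate
4 | methyl 2-[(1S)-4-oxocyclohex-2-en-1-yl]acetate | O=C1C=C[C@H](CC(=O)OC)CC1 | intermediate
5 | dimethyl malonate | COC(=O)CC(=O)OC | starting material
6 | methyl 3-methoxy-3-(trimethylsilyloxy)prop-2-enoate (silyl ketene acetal, not isolated) | COC(=O)C=C(OC)O[Si](C)(C)C | intermediate
7 | dimethyl 2-[(1S,6S)-6-(2-methoxy-2-oxoethyl)-3-(trimethylsilyloxy)cyclohex-2-en-1-yl]propanedioate (ring substituents trans) | C[Si](C)(C)OC1=C[C@@H](C(C(=O)OC)C(=O)OC)[C@H](CC(=O)OC)CC1 | intermediate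
8 | dimethyl 2-[(6S)-6-(2-methoxy-2-oxoethyl)-3-oxocyclohex-1-en-1-yl]propanedioate | O=C1C=C(C(C(=O)OC)C(=O)OC)[C@H](CC(=O)OC)CC1 | intermediate
9 | tributyl(propa-1,2-dien-1-yl)stannane | C=C=C[Sn](CCCC)(CCCC)CCCC | starting material
10 | dimethyl 2-[(1S,2S)-2-(2-methoxy-2-oxoethyl)-5-oxo-1-(prop-2-yn-1-yl)cyclohexyl]propanedioate (propargyl trans to the acetate arm) | O=C1C[C@](CC#C)(C(C(=O)OC)C(=O)OC)[C@H](CC(=O)OC)CC1 | intermediate
11 | dimethyl 2-[(1S,2S,5S)-5-hydroxy-2-(2-methoxy-2-oxoethyl)-6-methylidenebicyclo[3.2.1]octan-1-yl]propanedioate (rings C/D) | C=C1C[C@]2(C(C(=O)OC)C(=O)OC)C[C@@]1(O)CC[C@H]2CC(=O)OC | intermediate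
12 | methyl 5-bromopentanoate | COC(=O)CCCCBr | starting material
13 | dimethyl 13-hydroxy-5-oxo-1,2,3,4,18,19-hexanor-ent-gibberell-16-ene-7,20-dioate (rings B/C/D; C6 and C10 enolisable, not isolated) | C=C1C[C@]23C[C@@]1(O)CC[C@H]2C(C(=O)OC)C(=O)C3C(=O)OC | intermediate
14 | trimethyl 13-hydroxy-5-oxo-4,5-seco-18-nor-ent-gibberell-16-ene-7,19,20-trioate (C10: CO2Me α, 5-methoxy-5-oxopentyl chain β; C6 enolisable) | C=C1C[C@]23C[C@@]1(O)CC[C@H]2[C@](C(=O)OC)(CCCCC(=O)OC)C(=O)C3C(=O)OC | intermediate
15 | trimethyl 13-hydroxy-5-(trifluoromethanesulfonyloxy)-4,5-seco-18-nor-ent-gibberella-5,16-diene-7,19,20-trioate | C=C1C[C@]23C[C@@]1(O)CC[C@H]2[C@](C(=O)OC)(CCCCC(=O)OC)C(OS(=O)(=O)C(F)(F)F)=C3C(=O)OC | intermediate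
16 | trimethyl 13-hydroxy-18-nor-ent-gibberella-5,16-diene-7,19,20-trioate (C4–H, epimer mixture, not isolated) | C=C1C[C@]23C[C@@]1(O)CC[C@H]2[C@]1(C(=O)OC)CCCC(C(=O)OC)C1=C3C(=O)OC | intermediate
17 | trimethyl 13-hydroxy-ent-gibberella-5,16-diene-7,19,20-trioate | C=C1C[C@]23C[C@@]1(O)CC[C@H]2[C@]1(C(=O)OC)CCC[C@@](C)(C(=O)OC)C1=C3C(=O)OC | intermediate
18 | trimethyl 13-hydroxy-6-epi-ent-gibberell-16-ene-7,19,20-trioate (6-epi triester, not isolated) | C=C1C[C@]23C[C@@]1(O)CC[C@H]2[C@]1(C(=O)OC)CCC[C@@](C)(C(=O)OC)[C@H]1[C@H]3C(=O)OC | intermediate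
19 | trimethyl 13-hydroxy-ent-gibberell-16-ene-7,19,20-trioate (trimethyl ester of the target) | C=C1C[C@]23C[C@@]1(O)CC[C@H]2[C@]1(C(=O)OC)CCC[C@@](C)(C(=O)OC)[C@H]1[C@@H]3C(=O)OC | intermediate
20 | 13-hydroxy-ent-gibberell-16-ene-7,19,20-trioic acid (the target gibberellin) | C=C1C[C@]23C[C@@]1(O)CC[C@H]2[C@]1(C(=O)O)CCC[C@@](C)(C(=O)O)[C@H]1[C@@H]3C(=O)O | target

**Totals**
Total step count: 11. Longest linear sequence: 11 steps (from 1; all other building blocks are bought).

**Three steps most likely to fail**

Step 9 (the new ring closure). The risks are Claisen attack of the C4 enolate on the C20 ester and S–O cleavage of the triflate. The fallback uses known reactions and sets out from 11. The Dieckmann closure of step 7 is followed by alkylation with 1-bromo-3-chloropropane instead of 12, giving the 10β-(3-chloropropyl) keto diester F2. NaH/PhNTf2 gives its enol triflate F3. Negishi coupling with the Reformatsky reagent BrZnCH2CO2Me (Pd(PPh3)4, THF, 50 °C) attaches C4–C19 to C5 and gives the seco diene triester F4. LiN(SiMe3)2/NaI in THF–DMF then closes ring A by intramolecular C4-alkylation of the soft dienolate (6-exo-tet) to 16, which is methylated in the same flask with MeI, coming back to the route at 17.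

Step 5 (quaternary C8 by conjugate propargylation of a hindered enone). The fallback sets out from 8. Hosomi–Sakurai addition of (2-bromoallyl)trimethylsilane (TiCl4, CH2Cl2, –78 °C), the best-precedented way to quaternary β-carbons, gives the 2-bromoallyl ketone F1. An intramolecular Nozaki–Hiyama–Kishi reaction (CrCl2, NiCl2 cat., DMF) adds the alkenyl carbon C16 to the C13 ketone and closes ring D, coming back at 11.

Step 10 (reduction of a tetrasubstituted enoate; face selectivity at C5). The fallback sets out from 17. Thiolate demethylation under the conditions of step 11 gives the diene triacid F5. Li/NH3 (t-BuOH, –78 °C), a Birch-type reduction of an α,β-unsaturated carboxylate in which the two solvated axial carboxylates screen the α face even more strongly, gives 20 mixed with the 6-epi triacid F6. The mixture is re-esterified with Me3SiCHN2 to 19/18 and equilibrated with NaOMe, coming back at 19.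

**Further compounds**
F1 | step 5 | dimethyl 2-[1-(2-bromoprop-2-en-1-yl)-2-(2-methoxy-2-oxoethyl)-5-oxocyclohexyl]propanedioate (configuration as in 10) | O=C1C[C@](CC(Br)=C)(C(C(=O)OC)C(=O)OC)[C@H](CC(=O)OC)CC1
F2 | step 9 | dimethyl 10β-(3-chloropropyl)-13-hydroxy-5-oxo-1,2,3,4,18,19-hexanor-ent-gibberell-16-ene-7,20-dioate | C=C1C[C@]23C[C@@]1(O)CC[C@H]2[C@](C(=O)OC)(CCCCl)C(=O)C3C(=O)OC
F3 | step 9 | 5-enol triflate of F2 (C5–OTf, C5=C6) | C=C1C[C@]23C[C@@]1(O)CC[C@H]2[C@](C(=O)OC)(CCCCl)C(OS(=O)(=O)C(F)(F)F)=C3C(=O)OC
F4 | step 9 | trimethyl 3-chloro-13-hydroxy-3,4-seco-18-nor-ent-gibberella-5,16-diene-7,19,20-trioate | C=C1C[C@]23C[C@@]1(O)CC[C@H]2[C@](C(=O)OC)(CCCCl)C(CC(=O)OC)=C3C(=O)OC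
F5 | step 10 | 13-hydroxy-ent-gibberella-5,16-diene-7,19,20-trioic acid | C=C1C[C@]23C[C@@]1(O)CC[C@H]2[C@]1(C(=O)O)CCC[C@@](C)(C(=O)O)C1=C3C(=O)O
F6 | step 10 | 13-hydroxy-6-epi-ent-gibberell-16-ene-7,19,20-trioic acid | C=C1C[C@]23C[C@@]1(O)CC[C@H]2[C@]1(C(=O)O)CCC[C@@](C)(C(=O)O)[C@H]1[C@H]3C(=O)O
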